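Numbering: C1 is the tertiary carbinol carrying the C7 methylene, C2 the ketone, C3=C4 the alkene, C5 the ring carbon with the benzoate, and C6 the secondary carbinol. C5 is an allylic carbinol bonded to C4, the β-carbon of the cyclohexenone ring. The C4–C5 bond is therefore disconnected to a C4 vinyl metal and a C5 aldehyde. One nickel/chromium-mediated closure of an acyclic (Z)-β-iodoenone aldehyde makes this bond, the carbocycle and the C5 stereocentre together. It leaves the C5 hydroxyl as the only free one. The precursor holds O1 and O6 in a cis-dioxolane and C7 as its benzoate. Its C1 and C6 are C2 and C3 of D-mannose.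

Key step: step 9

Remarks on the chemistry
- Assumption: 1 is taken as a catalogue compound (the bis-acetonide of D-mannose). Compounds 3, 5 and 7–10 are carried as mixtures at the lactol or C2 carbinol centre, which is left undefined in their SMILES. They converge at 11.
- Atom map:
  - sugar C1 → C2, sugar C2 → C1, new CH2OH → C7, sugar C3 → C6, sugar C4 → C5;
  - sugar C5 and C6 are excised;
  - C3 and C4 come from the ethynyl unit.
- Choice of sugar: in a Fischer projection with C2 uppermost the target needs O1 and O6 both on the left. This is the C2/C3 pattern of D-mannose.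
- Order of events on the way to 13:
  - (a) C7 is benzoylated while it is the only primary hydroxyl and before any ynone exists. A free C7–OH could add to C4 and close a dihydropyranone.
  - (b) A C5 aldehyde next to a free C2 carbinol collapses to lactol 9. C5 is therefore reduced, C2 is oxidised first and C5 last.
  - (c) Iodide is added before the aldehyde is present. Otherwise the iodoallenol intermediate could attack C5 through C3 in a five-membered halo-aldol closure.
  - (d) The dioxolane holds the C2 acyl and C5 formyl groups cis and leaves no free β-hydroxyl for retro-aldol cleavage.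
- Configuration check:
  - C1 is S in 11–17.
  - C6 is S in 10–12, R in 13 and 14 (formyl outranks C1) and S in 15–17, with unchanged geometry throughout.
  - C5 is R in 15–17.

Step 1
Reactants: 1 2,3:5,6-di-O-isopropylidene-α-D-mannofuranose; 2 formaldehyde
Product: 3 2-C-(hydroxymethyl)-2,3:5,6-di-O-isopropylidene-D-mannofuranose (anomers)
Conditions: 37% aq HCHO, K2CO3, MeOH, reflux
Reagents that add atoms: formaldehyde C=O
Why: Base-mediated crossed aldol (hydroxymethylation) of the open aldehyde tautomer of a furanose lactol with non-enolisable formaldehyde; the aldol is reversible and only the epimer whose aldehyde is cis to sugar C4 on the dioxolane can re-close to the cis-fused furanose, so CH2OH replaces H-2 with retention and sets the future C1.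

Step 2
Reactants: 3 2-C-(hydroxymethyl)-2,3:5,6-di-O-isopropylidene-D-mannofuranose; 4 ethynylmagnesium bromide
Product: 5 1-C-ethynyl-2-C-(hydroxymethyl)-2,3:5,6-di-O-isopropylidene-D-mannitol (triol; C1 epimers)
Conditions: HC≡CMgBr (6 equiv), THF, 0 °C → rt; aq NH4Cl
Reagents that add atoms: ethynylmagnesium bromide C#C[Mg]Br
Why: Grignard addition to the aldehyde tautomer of the lactol after deprotonation of both hydroxyls; the new carbinol (future C2) forms as an epimer mixture, which is harmless because step 6 turns it into a ketone.

Step 3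
Reactants: 5 1-C-ethynyl-2-C-(hydroxymethyl)-2,3:5,6-di-O-isopropylidene-D-mannitol; 6 benzoyl chloride
Product: 7 2-C-(benzoyloxymethyl)-1-C-ethynyl-2,3:5,6-di-O-isopropylidene-D-mannitol (C1 epimers)
Conditions: BzCl (1.05 equiv), pyridine, CH2Cl2, −20 → 0 °C
Reagents that add atoms: benzoyl chloride O=C(Cl)c1ccccc1
Why: Rate-selective O-acylation of the only primary hydroxyl, since both secondary hydroxyls lie between branched carbons.

Step 4
Reactants: 7 2-C-(benzoyloxymethyl)-1-C-ethynyl-2,3:5,6-di-O-isopropylidene-D-mannitol
Product: 9 furanose lactol (ring O–C5(OH)–C6–C1–C2(C≡CH) cis-fused to the 1,6-dioxolane; C7H2OBz on C1), via tetraol 8 (not isolated)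
Conditions: AcOH–H2O 4:1, 40 °C; evaporate; NaIO4 (2.5 equiv), THF–H2O, 0 °C → rt
Reagents that add atoms: none
Why: Selective acid hydrolysis of the less substituted terminal dioxolane, then Malaprade glycol cleavage of the sugar C4–C5–C6 triol, which removes two carbons and leaves the future C5 as an aldehyde that the C2 hydroxyl captures as a lactol; no stereocentre of the target is touched.

Step 5
Reactants: 9 furanose lactol
Product: 10 [(4R,5S)-5-(hydroxymethyl)-4-(1-hydroxyprop-2-yn-1-yl)-2,2-dimethyl-1,3-dioxolan-4-yl]methyl benzoate (carbinol epimers)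
Conditions: NaBH4, EtOH, 0 °C; H2O
Reagents that add atoms: none
Why: Borohydride reduction of the lactol through its hydroxy aldehyde tautomer, chemoselective over benzoate and alkyne; it parks C5 as a primary alcohol so that C2 can be oxidised first.

Step 6
Reactants: 10 propargylic/primary diol
Product: 11 [(4S,5S)-5-(hydroxymethyl)-2,2-dimethyl-4-(prop-2-ynoyl)-1,3-dioxolan-4-yl]methyl benzoate
Conditions: activated MnO2 (large excess), CH2Cl2, rt
Reagents that add atoms: none
Why: Chemoselective MnO2 oxidation of an activated (propargylic) alcohol beside a saturated primary one; both C2 epimers converge on one ynone, which may rest reversibly as its five-membered hemiketal tautomer.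

Step 7
Reactants: 11 hydroxy ynone
Product: 12 [(4S,5S)-5-(hydroxymethyl)-4-[(2Z)-3-iodoprop-2-enoyl]-2,2-dimethyl-1,3-dioxolan-4-yl]methyl benzoate
Conditions: LiI, AcOH, MeCN, 0 °C → rt, dark
Reagents that add atoms: lithium iodide [Li+].[I-]
Why: Conjugate hydroiodination of an alkynyl ketone, in which iodide adds to C4 and the allenol is protonated anti to iodine to give the Z alkene under kinetic control, while ring–chain equilibration feeds the open ynone as the only acceptor.

Step 8
Reactants: 12 hydroxy (Z)-iodoenone
Product: 13 [(4S,5R)-5-formyl-4-[(2Z)-3-iodoprop-2-enoyl]-2,2-dimethyl-1,3-dioxolan-4-yl]methyl benzoate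
Conditions: Dess–Martin periodinane, CH2Cl2, 0 °C → rt, dark
Reagents that add atoms: none
Why: Dess–Martin oxidation of the primary alcohol under non-basic conditions that spare the Z-iodoenone and the epimerisable C6; the hemiketal tautomer carries only a tertiary hydroxyl and is drained through the open form.

Step 9
Reactants: 13 (Z)-iodoenone aldehyde
Product: 15 (1S,5R,6S)-1,6-O-isopropylidene-5-O-debenzoylzeylenone, via vinylchromium dichloride 14 (not isolated)
Conditions: CrCl2 (8 equiv), NiCl2 (0.1 equiv), degassed DMF, 5 mM, slow addition of 13, rt, dark; H2O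
Reagents that add atoms: none
Why: Zerovalent nickel, formed from NiCl2 by divalent chromium, inserts into the C4–I bond with retention, transmetalation to trivalent chromium gives 14, this adds to the C5 aldehyde and aqueous work-up frees the C5 hydroxyl. The reaction is an intramolecular Nozaki–Hiyama–Kishi coupling, and its closest known cases are couplings of (Z)-β-iodoenones and (Z)-β-iodoenoates with aldehydes. The cyclohexenone ring closes in a 6-exo-trig mode at the aldehyde carbonyl, a geometry only the Z vinyl metal can reach. C5 is under substrate control from C1 and C6: in the half-chair with C7 and O6 pseudo-equatorial the aldehyde oxygen should point outward toward chromium and away from the axial O1, so C5–O is expected to form trans to C6–O (5R). The step needs chemoselectivity for the aldehyde over the C2 ketone and the benzoate, which the weakly basic, aldehyde-selective organochromium provides, and freedom from enolisation and β-elimination, which the dioxolane and the neutral medium secure. High dilution and a low nickel loading hold back dimerisation of the vinyl metal.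

Step 10
Reactants: 15 1,6-O-isopropylidene-5-O-debenzoylzeylenone; 6 benzoyl chloride
Product: 16 (1S,5R,6S)-1,6-O-isopropylidenezeylenone
Conditions: BzCl, pyridine, DMAP (cat.), CH2Cl2, 0 °C
Reagents that add atoms: benzoyl chloride O=C(Cl)c1ccccc1
Why: DMAP-catalysed O-acylation of the only free hydroxyl with retention at C5, under weakly basic conditions that should not trigger elimination of the γ-acyloxy enone.

Step 11
Reactants: 16 1,6-O-isopropylidenezeylenone
Product: 17 zeylenone
Conditions: TFA–H2O 9:1, 0 °C → rt
Reagents that add atoms: none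
Why: Acid-catalysed acetal hydrolysis releases the cis C1/C6 diol; the benzoates and the enone tolerate cold aqueous TFA and no stereocentre is involved.

Compound list
1 | 2,3:5,6-di-O-isopropylidene-α-D-mannofuranose | O[C@@H]1[C@H]2OC(C)(C)O[C@H]2[C@H](O1)[C@H]1COC(C)(C)O1 | starting material
2 | formaldehyde | C=O | starting material
3 | 2-C-(hydroxymethyl)-2,3:5,6-di-O-isopropylidene-D-mannofuranose (anomers) | OC1[C@@]2(CO)OC(C)(C)O[C@H]2[C@H](O1)[C@H]1COC(C)(C)O1 | intermediate
4 | ethynylmagnesium bromide | C#C[Mg]Br | starting material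
5 | 1-C-ethynyl-2-C-(hydroxymethyl)-2,3:5,6-di-O-isopropylidene-D-mannitol (C1 epimers) | C#CC(O)[C@@]1(CO)OC(C)(C)O[C@H]1[C@H](O)[C@H]1COC(C)(C)O1 | intermediate
6 | benzoyl chloride | O=C(Cl)c1ccccc1 | starting material
7 | 2-C-(benzoyloxymethyl)-1-C-ethynyl-2,3:5,6-di-O-isopropylidene-D-mannitol (C1 epimers) | C#CC(O)[C@@]1(COC(=O)c2ccccc2)OC(C)(C)O[C@H]1[C@H](O)[C@H]1COC(C)(C)O1 | intermediate
8 | 2-C-(benzoyloxymethyl)-1-C-ethynyl-2,3-O-isopropylidene-D-mannitol (tetraol) | C#CC(O)[C@@]1(COC(=O)c2ccccc2)OC(C)(C)O[C@H]1[C@H](O)[C@H](O)CO | intermediate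
9 | furanose lactol, (4-ethynyl-6-hydroxy-2,2-dimethyl-tetrahydrofuro[3,4-d][1,3]dioxol-3a-yl)methyl benzoate, cis-fused | C#CC1OC(O)[C@@H]2OC(C)(C)O[C@]12COC(=O)c1ccccc1 | intermediate
10 | [(4R,5S)-5-(hydroxymethyl)-4-(1-hydroxyprop-2-yn-1-yl)-2,2-dimethyl-1,3-dioxolan-4-yl]methyl benzoate | C#CC(O)[C@@]1(COC(=O)c2ccccc2)OC(C)(C)O[C@H]1CO | intermediate
11 | [(4S,5S)-5-(hydroxymethyl)-2,2-dimethyl-4-(prop-2-ynoyl)-1,3-dioxolan-4-yl]methyl benzoate | C#CC(=O)[C@@]1(COC(=O)c2ccccc2)OC(C)(C)O[C@H]1CO | intermediate
12 | [(4S,5S)-5-(hydroxymethyl)-4-[(2Z)-3-iodoprop-2-enoyl]-2,2-dimethyl-1,3-dioxolan-4-yl]methyl benzoate | I/C=C\C(=O)[C@@]1(COC(=O)c2ccccc2)OC(C)(C)O[C@H]1CO | intermediate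
13 | [(4S,5R)-5-formyl-4-[(2Z)-3-iodoprop-2-enoyl]-2,2-dimethyl-1,3-dioxolan-4-yl]methyl benzoate | I/C=C\C(=O)[C@@]1(COC(=O)c2ccccc2)OC(C)(C)O[C@H]1C=O | intermediate
14 | vinylchromium dichloride derived from 13 (Cr in place of I, Z retained) | Cl[Cr](Cl)/C=C\C(=O)[C@@]1(COC(=O)c2ccccc2)OC(C)(C)O[C@H]1C=O | intermediate
15 | (1S,5R,6S)-1,6-O-isopropylidene-5-O-debenzoylzeylenone | O=C(OC[C@@]1(O2)C(=O)C=C[C@@H](O)[C@@H]1OC2(C)C)c1ccccc1 | intermediate
16 | (1S,5R,6S)-1,6-O-isopropylidenezeylenone | O=C(OC[C@@]1(O2)C(=O)C=C[C@@H](OC(=O)c3ccccc3)[C@@H]1OC2(C)C)c1ccccc1 | intermediate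
17 | zeylenone, (1S,5R,6S) | O=C(OC[C@@]1(O)C(=O)C=C[C@@H](OC(=O)c2ccccc2)[C@@H]1O)c1ccccc1 | target

Total step count: 11. Longest linear sequence: 11 (steps 1–11 from 1).

Steps most likely to fail

Step 9. The two faces of the aldehyde may be poorly differentiated, so that part or most of the material closes with C5–O cis to C6–O. Fallback:
- It sets out from 13. The closure is accepted as it comes and the cis alcohol 5-epi-1,6-O-isopropylidene-5-O-debenzoylzeylenone F1 is separated.
- F1 is esterified under Mitsunobu conditions (PhCO2H, PPh3, DIAD, toluene, 0 °C).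
- SN2 displacement of the activated allylic oxygen inverts C5 and installs the benzoate in the same operation, so the material comes back to the route at 16.
- C5 is then fixed by inversion and not by the addition itself. SN2′ attack at C3, the α-carbon of the enone, is electronically disfavoured.

Step 6. Oxidation of the hindered carbinol on the MnO2 surface may be slow or incomplete, and the free C5 hydroxyl may interfere in the ynone chemistry that follows. Fallback, which relies on protection and not on chemoselectivity:
- It sets out from 10. TESCl and imidazole (CH2Cl2, −40 °C) silylate only the primary hydroxyl to give the primary triethylsilyl ether of 10 F2.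
- Dess–Martin periodinane then gives the silyl-protected ynone F3.
- LiI/AcOH in MeCN gives the silyl-protected (Z)-iodoenone F4.
- AcOH–THF–H2O at rt removes the silyl group, and the sequence comes back at 12.

Step 7. Reversible iodide addition may erode the Z geometry, or addition may be sluggish because the acceptor is tied up as its hemiketal. Fallback, which sets the geometry by syn hydrogen delivery:
- It sets out from 10. N-iodosuccinimide with catalytic AgNO3 in acetone gives the 1-iodoalkyne diol F5.
- Diimide generated from 2-nitrobenzenesulfonylhydrazide and Et3N reduces it to the (Z)-3-iodoallylic alcohol diol F6.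
- MnO2 oxidises only the allylic carbinol, and the sequence comes back at 12.

Further compounds
F1 | step 9 | (1S,5S,6S)-5-epi-1,6-O-isopropylidene-5-O-debenzoylzeylenone | O=C(OC[C@@]1(O2)C(=O)C=C[C@H](O)[C@@H]1OC2(C)C)c1ccccc1
F2 | step 6 | primary triethylsilyl ether of 10 | C#CC(O)[C@@]1(COC(=O)c2ccccc2)OC(C)(C)O[C@H]1CO[Si](CC)(CC)CC
F3 | step 6 | silyl-protected ynone (triethylsilyl ether of 11) | C#CC(=O)[C@@]1(COC(=O)c2ccccc2)OC(C)(C)O[C@H]1CO[Si](CC)(CC)CC
F4 | step 6 | silyl-protected (Z)-iodoenone (triethylsilyl ether of 12) | I/C=C\C(=O)[C@@]1(COC(=O)c2ccccc2)OC(C)(C)O[C@H]1CO[Si](CC)(CC)CC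
F5 | step 7 | 1-iodoalkyne diol (C4-iodo derivative of 10) | IC#CC(O)[C@@]1(COC(=O)c2ccccc2)OC(C)(C)O[C@H]1CO
F6 | step 7 | (Z)-3-iodoallylic alcohol diol | I/C=C\C(O)[C@@]1(COC(=O)c2ccccc2)OC(C)(C)O[C@H]1CO
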